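## Structural features

The target is a trans-2,3-diaryl-2,3-dihydrobenzofuran. Benzo ring A (C3a to C7a) is fused to the five-membered ring O1–C2–C3, with the 4-hydroxyphenyl ring B on C2, the 3,5-dihydroxyphenyl ring C on C3, and an (E)-3,5-dihydroxystyryl arm on C5, para to O1. C2 and C3 are adjacent stereocentres, both S, with rings B and C on opposite faces of the five-membered ring; the stereo tags in the target SMILES were checked and agree with this. The fragile sites are the C2–O1 bond (an aryl ether at a para-oxygenated benzylic carbon, which ionises under acid), the doubly benzylic C3–H, the E-stilbene and the five phenols. The real difficulty is to impose absolute configuration on the C2/C3 pair and then to free five phenols without opening the heterocycle. Ring A carries only three substituents (O1 on C7a, C3 on C3a, the styryl arm on C5), while C4, C6 and C7 bear hydrogen. Ring A can therefore be built last from three two-carbon alkyne units: C3a≡C4 hanging from C3, C7a≡C7 hanging from O1 as an ynol ether, and C5≡C6 carrying the arm. The stereochemical problem thereby becomes that of an acyclic anti-1,2-diaryl homopropargylic alcohol. Benzofuran locants are used below for the corresponding atoms of all intermediates.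

## Logic of the disconnections

**20 to 19.** The five phenolic O–H bonds are traced back to O–CH3 bonds. Free phenols would not survive the organozinc, organolithium and hydride chemistry, and the methyl ethers are already present in the aryl building blocks, so no protection step is spent. The demand is that the last step cleaves five methyl–oxygen bonds without ionising C2–O1. A boron Lewis acid with a soft iodide nucleophile at low temperature is therefore planned in place of BBr3 at room temperature.

**19 to 18.** C7–H is traced back to C7–Si. The silyl group is absent from the target; it is introduced because it decides the regiochemistry of ring A formation and because ipso-protonation removes it readily from a position ortho to O1. It must be removed before the demethylation, since boron halides attack aryl–silicon bonds, and with acid mild enough for the stilbene and for C2–O1.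

**18 to 14 and 17 (key).** Three bonds of ring A are cut: C3a–C7a, C4–C5 and C6–C7. Both rings of the benzofuran disappear; 14 holds all the stereochemistry and 17 holds the complete arm. The forward step must couple 14 with 17 and not either with itself, place the arm on C5 and not C6, use the alkyne of 17 and not its alkene, and run at room temperature because of the ynol ether. For regiocontrol C4 must be C–H and C7 must carry the bulky group.

**17 to 1 and 15 (through 16).** The C=C bond of the arm is cut. An E-selective phosphonate olefination delivers the enyne already carrying its alkyne, so no cross-coupling step is needed.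

**14 to 13.** C4–H is traced back to C4–SiMe3. A free terminal alkyne at C4 would be metalated by the bases needed to build the ynol ether and silylated together with the ynol terminus, so the two alkyne ends could not be told apart. Two different caps are therefore used: trimethylsilyl on C4 (labile) and triethylsilyl on C7 (markedly slower to cleave with methoxide). Trimethylsilyl on C7 would be the smallest group for the cyclotrimerisation, but it could not be distinguished from the C4 cap. The demand is a methanolysis that stops after the trimethylsilyl group.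

**13 to 11 to 8 and 9 (through 12 and 10).** The O1–C7a bond and the C7–Si bond are cut; C7a and C7 both come from 9. This reduces the diyne to a secondary alcohol. The forward steps must tolerate a hindered benzylic alkoxide and an acidic C3–H.

**8 to 5 and 6 (through 7).** The C2–C3 bond is cut. This is the only step that creates stereocentres. C3 comes from the axis of 7 (itself from the carbinol centre of 5), and C2 follows from the anti preference of the cyclic transition state.

**5 to 4 to 1 and 2 (through 3).** The C3–C3a bond is cut, leaving a catalytic asymmetric alkynylation of an aryl aldehyde.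

**Descriptors.** No centre is inverted after step 3, but the CIP labels change. The C3 carbon is S in 8, 11 and 13 (the silylalkyne outranks ring C), R in 14 (ring C outranks the free alkyne) and S again in 18 to 20 (C3a outranks ring C). The anti diyne 14 is thus (1S,2R), and it maps atom for atom onto the (2S,3S)-trans target.

## Other disconnections considered

**Alternative 1:** The cut runs through C2–ring B and C3–C3a; O1–C7a and the arm are left for later. Forward, the alkenyl boronate A1 and the aryllithium A2 form a four-coordinate borate. The aryl triflate A3 adds oxidatively to zerovalent palladium (from Pd(OAc)2 and a chiral MandyPhos ligand), the arylpalladium binds the alkene, ring B shifts from boron to C2 anti to the metal, and reductive elimination would give A4.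
- In favour: both stereocentres would be set in one catalytic enantioselective step from achiral partners. Anti addition across the E-alkene is stereospecific and maps onto the trans ring after stereoretentive C–B oxidation and closure of O1–C7a by fluoride displacement. On the source of chirality this is the better plan.
- Against: β-aryl alkenyl borates are demanding in this reaction, since the 1,2-shift is slowed and direct Suzuki coupling of either boron ligand competes. The ring closure needs a hindered benzylic alkoxide to displace a fluoride activated only by a para ester. The ester must still be converted into the arm by reduction and olefination.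
- Comparison: structurally ring A arrives intact and no silyl director is needed, but the arm costs about three extra steps, whereas the chosen plan installs it in the key step. Mechanistically the stereo-defining step is intermolecular and ligand-controlled, where the chosen plan uses chirality transfer. Step economy is about equal, at eight to nine steps.

**Alternative 2:** The cut runs through C7a–O1 and C3a–C3. Forward, CsF would release a 3-chloro-4-bromoaryne from A5; the oxygen of the epoxide A6 would attack C7a, and the aryl anion at C3a would bond to the ring C carbon as its C–O bond breaks, giving A7.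
- In favour: it is convergent, the heterocycle forms in one step, and the chirality comes from an asymmetric epoxidation of a stilbene, which is at least the equal of the chirality transfer used here.
- Against: the aryl anion cannot reach C3 from the back, so the C–C bond would form through an ion pair or benzylic cation, with possible leakage at C3 and competing rearrangement of the epoxide. Scission at the ring C carbon and not the ring B carbon rests only on the deactivating triflate. The end game must then tell bromide, chloride and triflate apart: Heck reaction with A8 at the bromide, hydrodechlorination without reducing the stilbene, triflate cleavage and demethylation.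
- Comparison: in convergence it equals the chosen plan. Mechanistically its stereocentres take part in the ring-forming step, whereas in the chosen plan they are spectators. Step economy is no better, because A5 and the four-step end game offset the short key step.

**Alternative 3:** The cut runs through C2–C3 and O1–C2. Forward, Cs2CO3 would release an ortho-quinone methide from the sulfone A9 and an ylide from the chiral sulfonium salt A10. The ylide carbon adds to C3, and the phenoxide displaces the thiolane at C2 to give A11; a Heck reaction of A11 with A8 then leads to 19.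
- In favour: it is metal-free, mild and trans-selective through the anti betaine and SN2 closure, with rings A and C preassembled. It needs about six to seven steps, so on step economy it is the better plan.
- Against: the enantioselectivity depends on a stoichiometric chiral sulfide (the enantiomer of A10 would be chosen to match) in an intermolecular addition of a semi-stabilised benzylic ylide that may be reversible. An aryl-substituted quinone methide is a less reactive acceptor.
- Comparison: structurally it keeps ring A and adds only the arm. Mechanistically both stereocentres are created at once, whereas the chosen plan sets them in a reagent-controlled closed transition state before any ring exists. The end game from 19 is the same, so on that point the two are equal.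

Key step: step 8

Assumption: the sense of induction of (S,S)-ProPhenol in step 1 is assigned by analogy; if a Mosher ester check of 4 shows the opposite sense, the (R,R)-ligand is used and nothing else changes.
Assumption: 15 is treated as a catalogue reagent; otherwise it is one Arbuzov step from 3-bromo-1-(trimethylsilyl)propyne and triethyl phosphite.

## Route

Step 1
Reactants: 1 3,5-dimethoxybenzaldehyde; 2 trimethylsilylacetylene
Product: 4 (R)-1-(3,5-dimethoxyphenyl)-3-(trimethylsilyl)prop-2-yn-1-ol, via methyl[(trimethylsilyl)ethynyl]zinc 3 (not isolated)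
Conditions: 2 (3 equiv), Me2Zn (3 equiv, toluene solution), (S,S)-ProPhenol (10 mol %), toluene, 0 → 4 °C; aq NH4Cl
Reagents that add atoms: none
Why: Catalytic enantioselective alkynylation of an aldehyde: Me2Zn metalates 2 to the zinc acetylide 3, which is delivered to one face of the zinc-bound aldehyde inside the dinuclear zinc–ligand pocket, so the ligand sets the carbinol centre. Aryl aldehydes and silylacetylenes are standard substrates for this reaction.

Step 2
Reactants: 4 (R)-1-(3,5-dimethoxyphenyl)-3-(trimethylsilyl)prop-2-yn-1-ol
Product: 5 (R)-1-(3,5-dimethoxyphenyl)-3-(trimethylsilyl)prop-2-yn-1-yl methanesulfonate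
Conditions: MsCl (1.2 equiv), Et3N (1.5 equiv), CH2Cl2, −78 °C; cold NaHCO3 work-up, crude used at once
Reagents that add atoms: methanesulfonyl chloride, CS(=O)(=O)Cl
Why: O-Sulfonylation (mesylation) leaves the C–O bond and hence the R configuration untouched. The two meta-methoxy groups do not stabilise a benzylic cation, so the mesylate should persist at low temperature long enough to be used crude.

Step 3
Reactants: 5 (R)-1-(3,5-dimethoxyphenyl)-3-(trimethylsilyl)prop-2-yn-1-yl methanesulfonate; 6 4-methoxybenzaldehyde
Product: 8 (1S,2S)-2-(3,5-dimethoxyphenyl)-1-(4-methoxyphenyl)-4-(trimethylsilyl)but-3-yn-1-ol, via (aS)-allenylzinc reagent 7 (not isolated)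
Conditions: Pd(OAc)2 (5 mol %), PPh3 (5 mol %), Et2Zn (3 equiv, hexane solution), THF, −78 → −20 °C; aq NH4Cl
Reagents that add atoms: none
Why: Marshall propargylation: zerovalent palladium displaces the mesylate in an anti SN2′ sense, transmetalation to zinc with retention gives the allenylzinc 7, and 7 adds to 6 through a closed six-membered SE2′ transition state. The axis of 7 fixes C3 (net inversion at the former mesylate carbon), and the aldehyde aryl group lies away from the allenyl aryl group in that transition state, which fixes C2 and gives the anti alcohol.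

Step 4
Reactants: 8 (1S,2S)-2-(3,5-dimethoxyphenyl)-1-(4-methoxyphenyl)-4-(trimethylsilyl)but-3-yn-1-ol; 9 trichloroethylene
Product: 11 {(3S,4S)-4-[(E)-1,2-dichloroethenyloxy]-3-(3,5-dimethoxyphenyl)-4-(4-methoxyphenyl)but-1-yn-1-yl}trimethylsilane, via dichloroacetylene 10 (not isolated)
Conditions: KH (1.5 equiv, oil dispersion), THF, 0 °C; then 9 (1.2 equiv), −50 → 0 °C, argon
Reagents that add atoms: none
Why: Ynol ether synthesis by the trichloroethylene route: the potassium alkoxide eliminates HCl from 9 to give 10 and then adds to it in a trans sense, giving the E-dichlorovinyl ether. No bond to C2 or C3 is touched, and the silyl cap keeps the C4 alkyne from being metalated.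

Step 5
Reactants: 11 {(3S,4S)-4-[(E)-1,2-dichloroethenyloxy]-3-(3,5-dimethoxyphenyl)-4-(4-methoxyphenyl)but-1-yn-1-yl}trimethylsilane
Product: 13 triethyl({[(1S,2S)-2-(3,5-dimethoxyphenyl)-1-(4-methoxyphenyl)-4-(trimethylsilyl)but-3-yn-1-yl]oxy}ethynyl)silane, via lithium alkoxyacetylide 12 (not isolated)
Conditions: n-BuLi (2.1 equiv), THF, −78 °C; Et3SiCl (1.5 equiv), −78 → −30 °C; NaHCO3 work-up, Et3N-deactivated silica
Reagents that add atoms: chlorotriethylsilane, CC[Si](Cl)(CC)CC
Why: Dehydrochlorination followed by lithium–chlorine exchange converts the dichlorovinyl ether into the lithium acetylide 12, which is C-silylated by Et3SiCl. The vinylic C–H is removed far faster than the hindered C3–H at −78 °C, and triethylsilyl is chosen so that the two alkyne caps can be told apart in step 6.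

Step 6
Reactants: 13 triethyl({[(1S,2S)-2-(3,5-dimethoxyphenyl)-1-(4-methoxyphenyl)-4-(trimethylsilyl)but-3-yn-1-yl]oxy}ethynyl)silane
Product: 14 triethyl({[(1S,2R)-2-(3,5-dimethoxyphenyl)-1-(4-methoxyphenyl)but-3-yn-1-yl]oxy}ethynyl)silane
Conditions: K2CO3 (0.2 equiv), MeOH–THF 1:1, 0 °C, stopped when 13 is consumed; kept below 20 °C and used at once
Reagents that add atoms: none
Why: Base-catalysed methanolysis of an alkynylsilane: methoxide attacks the unhindered trimethylsilyl group much faster than the triethylsilyl group, whose ethyl groups shield silicon, so only the C4 alkyne is freed. The stereocentres are not involved; the descriptor at C3 changes from S to R only because the CIP priorities change.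

Step 7
Reactants: 1 3,5-dimethoxybenzaldehyde; 15 diethyl [3-(trimethylsilyl)prop-2-yn-1-yl]phosphonate
Product: 17 1-[(E)-but-1-en-3-yn-1-yl]-3,5-dimethoxybenzene, via silylated enyne 16 (not isolated)
Conditions: NaN(SiMe3)2 (1.05 equiv), THF, −78 → 0 °C; then MeOH, K2CO3 (1.5 equiv), 20 °C
Reagents that add atoms: none
Why: Horner–Wadsworth–Emmons olefination with a propargylic phosphonate, which is E-selective with aromatic aldehydes because the alkyne-stabilised carbanion adds reversibly. The C-silyl group of 16 is then removed in the same flask by base-catalysed methanolysis.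

Step 8
Reactants: 14 triethyl({[(1S,2R)-2-(3,5-dimethoxyphenyl)-1-(4-methoxyphenyl)but-3-yn-1-yl]oxy}ethynyl)silane; 17 1-[(E)-but-1-en-3-yn-1-yl]-3,5-dimethoxybenzene
Product: 18 [(2S,3S)-3-(3,5-dimethoxyphenyl)-5-[(E)-2-(3,5-dimethoxyphenyl)ethenyl]-2-(4-methoxyphenyl)-2,3-dihydro-1-benzofuran-7-yl]triethylsilane
Conditions: Cp*RuCl(cod) (10 mol %), 17 (3 equiv), ClCH2CH2Cl, 20 °C, 14 added over 4 h by syringe pump, argon
Reagents that add atoms: none
Why: Loss of cod lets the Cp*RuCl fragment of divalent ruthenium bind both alkynes of 14, and oxidative cyclisation gives a ruthenacyclopentatriene of formally tetravalent ruthenium in which C3a–C7a is formed and the metal is bonded to C4 and C7. This closes the dihydrofuran ring around the O1–C2–C3 tether, the normal five-membered mode for a 1,6-diyne. The terminal alkyne of 17 then adds across the unhindered Ru–C4 bond with its substituted carbon joining C4 and its CH end on the metal, and reductive elimination joins C6 to C7, closing benzene ring A in a formal (2+2+2) cycloaddition. The closest known reaction type is the Cp*RuCl(cod)-catalysed cyclotrimerisation of unsymmetrical 1,6-diynes with terminal alkynes, which places the new substituent meta to the substituent on the diyne terminus. No stereocentre is formed: C2 and C3 are sp3 spectators, so the anti relationship of 14 appears unchanged as trans in 18. Regioselectivity (arm on C5, not C6) is secured by the triethylsilyl group on C7, which blocks the Ru–C7 side, while C4 is deliberately left as C–H. Chemoselectivity for the alkyne of 17 over its alkene rests on the stronger binding of alkynes to this catalyst, and cross-selectivity on slow addition of 14 to an excess of 17. Room temperature is essential because the secondary ynol ether would fragment by a retro-ene path on heating.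

Step 9
Reactants: 18 [(2S,3S)-3-(3,5-dimethoxyphenyl)-5-[(E)-2-(3,5-dimethoxyphenyl)ethenyl]-2-(4-methoxyphenyl)-2,3-dihydro-1-benzofuran-7-yl]triethylsilane
Product: 19 (2S,3S)-3-(3,5-dimethoxyphenyl)-5-[(E)-2-(3,5-dimethoxyphenyl)ethenyl]-2-(4-methoxyphenyl)-2,3-dihydro-1-benzofuran
Conditions: CF3CO2H (10 equiv), CH2Cl2, 0 °C, short reaction time; aq NaHCO3
Reagents that add atoms: none
Why: Electrophilic ipso-protodesilylation of an arylsilane: C7 is ortho to O1, so protonation there gives a cation stabilised by the oxygen and by the β-silicon, and loss of the silyl group restores ring A. Short exposure at 0 °C limits protonation of the stilbene and ionisation at C2, and C3 is not touched.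

Step 10
Reactants: 19 (2S,3S)-3-(3,5-dimethoxyphenyl)-5-[(E)-2-(3,5-dimethoxyphenyl)ethenyl]-2-(4-methoxyphenyl)-2,3-dihydro-1-benzofuran
Product: 20 (2S,3S)-trans-δ-viniferin, 5-[(2S,3S)-5-[(E)-2-(3,5-dihydroxyphenyl)ethenyl]-2-(4-hydroxyphenyl)-2,3-dihydro-1-benzofuran-3-yl]benzene-1,3-diol
Conditions: BCl3 (15 equiv), n-Bu4NI (15 equiv), CH2Cl2, −78 → 0 °C, dark, argon; ice-water, then aq NaHCO3
Reagents that add atoms: none
Why: Lewis-acid-assisted SN2 demethylation of aryl methyl ethers: boron binds each methoxy oxygen and iodide removes the methyl group as iodomethane. The soft nucleophile at low temperature lets cleavage at the unhindered methyl carbons outrun ionisation of C2–O1, and hydrolysis of the aryl borates on work-up gives the pentaphenol with C2 and C3 unchanged.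

## Compound list

1 | 3,5-dimethoxybenzaldehyde | COc1cc(C=O)cc(OC)c1 | starting material
2 | trimethylsilylacetylene | C#C[Si](C)(C)C | starting material
3 | methyl[(trimethylsilyl)ethynyl]zinc | C[Zn]C#C[Si](C)(C)C | intermediate (not isolated)
4 | (R)-1-(3,5-dimethoxyphenyl)-3-(trimethylsilyl)prop-2-yn-1-ol | COc1cc(OC)cc([C@@H](O)C#C[Si](C)(C)C)c1 | intermediate
5 | (R)-1-(3,5-dimethoxyphenyl)-3-(trimethylsilyl)prop-2-yn-1-yl methanesulfonate | COc1cc(OC)cc([C@@H](OS(C)(=O)=O)C#C[Si](C)(C)C)c1 | intermediate
6 | 4-methoxybenzaldehyde | COc1ccc(C=O)cc1 | starting material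
7 | (aS)-[3-(3,5-dimethoxyphenyl)-1-(trimethylsilyl)propa-1,2-dien-1-yl](ethyl)zinc | CC[Zn]C([Si](C)(C)C)=[C@@]=C([H])c1cc(OC)cc(OC)c1 | intermediate (not isolated)
8 | (1S,2S)-2-(3,5-dimethoxyphenyl)-1-(4-methoxyphenyl)-4-(trimethylsilyl)but-3-yn-1-ol | COc1ccc([C@H]([C@@H](c2cc(OC)cc(OC)c2)C#C[Si](C)(C)C)O)cc1 | intermediate
9 | trichloroethylene | ClC=C(Cl)Cl | starting material
10 | dichloroacetylene | ClC#CCl | intermediate (not isolated)
11 | {(3S,4S)-4-[(E)-1,2-dichloroethenyloxy]-3-(3,5-dimethoxyphenyl)-4-(4-methoxyphenyl)but-1-yn-1-yl}trimethylsilane | COc1ccc([C@H]([C@@H](c2cc(OC)cc(OC)c2)C#C[Si](C)(C)C)O/C(Cl)=C\Cl)cc1 | intermediate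
12 | lithium 2-{[(1S,2S)-2-(3,5-dimethoxyphenyl)-1-(4-methoxyphenyl)-4-(trimethylsilyl)but-3-yn-1-yl]oxy}ethyn-1-ide | COc1ccc([C@H]([C@@H](c2cc(OC)cc(OC)c2)C#C[Si](C)(C)C)OC#C[Li])cc1 | intermediate (not isolated)
13 | triethyl({[(1S,2S)-2-(3,5-dimethoxyphenyl)-1-(4-methoxyphenyl)-4-(trimethylsilyl)but-3-yn-1-yl]oxy}ethynyl)silane | COc1ccc([C@H]([C@@H](c2cc(OC)cc(OC)c2)C#C[Si](C)(C)C)OC#C[Si](CC)(CC)CC)cc1 | intermediate
14 | triethyl({[(1S,2R)-2-(3,5-dimethoxyphenyl)-1-(4-methoxyphenyl)but-3-yn-1-yl]oxy}ethynyl)silane | COc1ccc([C@H]([C@@H](c2cc(OC)cc(OC)c2)C#C)OC#C[Si](CC)(CC)CC)cc1 | intermediate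
15 | diethyl [3-(trimethylsilyl)prop-2-yn-1-yl]phosphonate | CCOP(=O)(CC#C[Si](C)(C)C)OCC | starting material
16 | [(E)-4-(3,5-dimethoxyphenyl)but-3-en-1-yn-1-yl]trimethylsilane | COc1cc(/C=C/C#C[Si](C)(C)C)cc(OC)c1 | intermediate (not isolated)
17 | 1-[(E)-but-1-en-3-yn-1-yl]-3,5-dimethoxybenzene | C#C/C=C/c1cc(OC)cc(OC)c1 | intermediate
18 | [(2S,3S)-3-(3,5-dimethoxyphenyl)-5-[(E)-2-(3,5-dimethoxyphenyl)ethenyl]-2-(4-methoxyphenyl)-2,3-dihydro-1-benzofuran-7-yl]triethylsilane | COc1ccc([C@H]2Oc3c([Si](CC)(CC)CC)cc(/C=C/c4cc(OC)cc(OC)c4)cc3[C@@H]2c2cc(OC)cc(OC)c2)cc1 | intermediate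
19 | (2S,3S)-3-(3,5-dimethoxyphenyl)-5-[(E)-2-(3,5-dimethoxyphenyl)ethenyl]-2-(4-methoxyphenyl)-2,3-dihydro-1-benzofuran | COc1ccc([C@H]2Oc3ccc(/C=C/c4cc(OC)cc(OC)c4)cc3[C@@H]2c2cc(OC)cc(OC)c2)cc1 | intermediate
20 | (2S,3S)-trans-δ-viniferin | Oc1ccc([C@H]2Oc3ccc(/C=C/c4cc(O)cc(O)c4)cc3[C@@H]2c2cc(O)cc(O)c2)cc1 | target

## Step count and least certain steps

Total: 10 steps. Longest linear sequence: 9 steps (steps 1 to 6, then 8, 9 and 10); step 7 is a one-step branch.

**Step 8 (key).** The most likely failure is diversion of the catalyst. Oxidative cyclisation of an electron-rich, silyl-capped ynol ether diyne may be slow, and the conjugated enyne may then bind ruthenium through its alkene or oligomerise, so that cross-coupling is lost. Erosion of the C5/C6 regiocontrol is the second risk.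
Fallback, from 14 back to 18: 14 would be cyclotrimerised under the same Cp*RuCl(cod) conditions with prop-2-yn-1-ol, a small unconjugated terminal alkyne, to give [(2S,3S)-3-(3,5-dimethoxyphenyl)-2-(4-methoxyphenyl)-7-(triethylsilyl)-2,3-dihydro-1-benzofuran-5-yl]methanol F1. Oxidation with MnO2 in CH2Cl2 would give (2S,3S)-3-(3,5-dimethoxyphenyl)-2-(4-methoxyphenyl)-7-(triethylsilyl)-2,3-dihydro-1-benzofuran-5-carbaldehyde F2. A Horner–Wadsworth–Emmons reaction of F2 with diethyl (3,5-dimethoxybenzyl)phosphonate (KOt-Bu, THF, 0 °C) would then build the E-alkene and return to 18.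

**Step 3.** The aryl substituent may speed loss of axial chirality in the allenylpalladium and allenylzinc species, and an aromatic aldehyde may give incomplete anti facial selectivity. Ionisation of the benzylic mesylate before palladium reacts would have the same effect.
Fallback, from 8 as obtained back to stereochemically uniform 8: the alcohol would be esterified with (S)-2-methoxy-2-phenylacetic acid (DCC, DMAP, CH2Cl2) to (1S,2S)-2-(3,5-dimethoxyphenyl)-1-(4-methoxyphenyl)-4-(trimethylsilyl)but-3-yn-1-yl (2S)-2-methoxy-2-phenylacetate F3. The esters of the minor enantiomer and of the syn isomer are diastereomers of F3 and would be removed by chromatography or crystallisation. Reductive cleavage with i-Bu2AlH at −78 °C would return 8 without touching the C4 silyl group.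

**Step 4.** The hindered potassium alkoxide may fragment by retro-propargylation to 6 and a stabilised propargyl anion, or may add sluggishly to 10. The same substrate class also carries the acidic C3–H into the organolithium step 5, where β-elimination of the ynolate is conceivable.
Fallback, from 8 to 13: formylation with acetic formic anhydride and pyridine would give (1S,2S)-2-(3,5-dimethoxyphenyl)-1-(4-methoxyphenyl)-4-(trimethylsilyl)but-3-yn-1-yl formate F4 without any alkoxide. Ramirez olefination (PPh3, CBr4, CH2Cl2) would convert F4 into {(3S,4S)-4-(2,2-dibromoethenyloxy)-3-(3,5-dimethoxyphenyl)-4-(4-methoxyphenyl)but-1-yn-1-yl}trimethylsilane F5. Treatment with n-BuLi (2.1 equiv, −78 °C) would effect a Corey–Fuchs-type bromine–lithium exchange, 1,2-shift and acetylide formation, both faster than deprotonation at C3, to give 12; Et3SiCl would then give 13.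

**Step 6.** Chemoselectivity may be lost if methoxide also attacks the triethylsilyl group on the ynol ether, or if the base removes C3–H and expels the ynolate.
Fallback, from 11 to 19: 11 would be treated with n-BuLi and then t-BuMe2SiOTf to give tert-butyl({[(1S,2S)-2-(3,5-dimethoxyphenyl)-1-(4-methoxyphenyl)-4-(trimethylsilyl)but-3-yn-1-yl]oxy}ethynyl)dimethylsilane F6, whose ynol cap is inert to K2CO3 in MeOH. Methanolysis would give tert-butyl({[(1S,2R)-2-(3,5-dimethoxyphenyl)-1-(4-methoxyphenyl)but-3-yn-1-yl]oxy}ethynyl)dimethylsilane F7. Cyclotrimerisation with 17 as in step 8 would give tert-butyl[(2S,3S)-3-(3,5-dimethoxyphenyl)-5-[(E)-2-(3,5-dimethoxyphenyl)ethenyl]-2-(4-methoxyphenyl)-2,3-dihydro-1-benzofuran-7-yl]dimethylsilane F8. Protodesilylation of F8 with CF3CO2H, for longer than in step 9, would return to 19.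

**Step 10.** The Lewis acid may ionise the C2–O1 bond, opening the ring with halide capture at C2 before all five methyl groups are removed; acid-induced reaction of the stilbene is a lesser risk.
Fallback, from 19 to 20: the opening would be accepted and reversed. Excess BBr3 (CH2Cl2, −78 → 0 °C) would cleave all methyl ethers and the C2–O1 bond to give 5-[(1S)-2-bromo-1-{5-[(E)-2-(3,5-dihydroxyphenyl)ethenyl]-2-hydroxyphenyl}-2-(4-hydroxyphenyl)ethyl]benzene-1,3-diol F9, a mixture at the bromine-bearing carbon. NaHCO3 in aqueous acetone would eliminate HBr to give the para-quinone methide 4-[(2S)-2-(3,5-dihydroxyphenyl)-2-{5-[(E)-2-(3,5-dihydroxyphenyl)ethenyl]-2-hydroxyphenyl}ethylidene]cyclohexa-2,5-dien-1-one F10. The ring A phenol would add to F10 at C2 in a 5-exo closure, trans to ring C under control of the untouched C3, giving 20.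

## Further compounds

F1 | step 8 | [(2S,3S)-3-(3,5-dimethoxyphenyl)-2-(4-methoxyphenyl)-7-(triethylsilyl)-2,3-dihydro-1-benzofuran-5-yl]methanol | COc1ccc([C@H]2Oc3c([Si](CC)(CC)CC)cc(CO)cc3[C@@H]2c2cc(OC)cc(OC)c2)cc1
F2 | step 8 | (2S,3S)-3-(3,5-dimethoxyphenyl)-2-(4-methoxyphenyl)-7-(triethylsilyl)-2,3-dihydro-1-benzofuran-5-carbaldehyde | COc1ccc([C@H]2Oc3c([Si](CC)(CC)CC)cc(C=O)cc3[C@@H]2c2cc(OC)cc(OC)c2)cc1
F3 | step 3 | (1S,2S)-2-(3,5-dimethoxyphenyl)-1-(4-methoxyphenyl)-4-(trimethylsilyl)but-3-yn-1-yl (2S)-2-methoxy-2-phenylacetate | COc1ccc([C@H]([C@@H](c2cc(OC)cc(OC)c2)C#C[Si](C)(C)C)OC(=O)[C@@H](OC)c2ccccc2)cc1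
F4 | step 4 | (1S,2S)-2-(3,5-dimethoxyphenyl)-1-(4-methoxyphenyl)-4-(trimethylsilyl)but-3-yn-1-yl formate | COc1ccc([C@H]([C@@H](c2cc(OC)cc(OC)c2)C#C[Si](C)(C)C)OC=O)cc1
F5 | step 4 | {(3S,4S)-4-(2,2-dibromoethenyloxy)-3-(3,5-dimethoxyphenyl)-4-(4-methoxyphenyl)but-1-yn-1-yl}trimethylsilane | COc1ccc([C@H]([C@@H](c2cc(OC)cc(OC)c2)C#C[Si](C)(C)C)OC=C(Br)Br)cc1
F6 | step 6 | tert-butyl({[(1S,2S)-2-(3,5-dimethoxyphenyl)-1-(4-methoxyphenyl)-4-(trimethylsilyl)but-3-yn-1-yl]oxy}ethynyl)dimethylsilane | COc1ccc([C@H]([C@@H](c2cc(OC)cc(OC)c2)C#C[Si](C)(C)C)OC#C[Si](C)(C)C(C)(C)C)cc1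
F7 | step 6 | tert-butyl({[(1S,2R)-2-(3,5-dimethoxyphenyl)-1-(4-methoxyphenyl)but-3-yn-1-yl]oxy}ethynyl)dimethylsilane | COc1ccc([C@H]([C@@H](c2cc(OC)cc(OC)c2)C#C)OC#C[Si](C)(C)C(C)(C)C)cc1
F8 | step 6 | tert-butyl[(2S,3S)-3-(3,5-dimethoxyphenyl)-5-[(E)-2-(3,5-dimethoxyphenyl)ethenyl]-2-(4-methoxyphenyl)-2,3-dihydro-1-benzofuran-7-yl]dimethylsilane | COc1ccc([C@H]2Oc3c([Si](C)(C)C(C)(C)C)cc(/C=C/c4cc(OC)cc(OC)c4)cc3[C@@H]2c2cc(OC)cc(OC)c2)cc1
F9 | step 10 | 5-[(1S)-2-bromo-1-{5-[(E)-2-(3,5-dihydroxyphenyl)ethenyl]-2-hydroxyphenyl}-2-(4-hydroxyphenyl)ethyl]benzene-1,3-diol | Oc1ccc(C(Br)[C@@H](c2cc(O)cc(O)c2)c2cc(/C=C/c3cc(O)cc(O)c3)ccc2O)cc1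
F10 | step 10 | 4-[(2S)-2-(3,5-dihydroxyphenyl)-2-{5-[(E)-2-(3,5-dihydroxyphenyl)ethenyl]-2-hydroxyphenyl}ethylidene]cyclohexa-2,5-dien-1-one | O=C1C=CC(=C[C@@H](c2cc(O)cc(O)c2)c2cc(/C=C/c3cc(O)cc(O)c3)ccc2O)C=C1
A1 | alternative 1 | 2-[(E)-2-(3,5-dimethoxyphenyl)ethenyl]-4,4,5,5-tetramethyl-1,3,2-dioxaborolane | COc1cc(/C=C/B2OC(C)(C)C(C)(C)O2)cc(OC)c1
A2 | alternative 1 | (4-methoxyphenyl)lithium | [Li]c1ccc(OC)cc1
A3 | alternative 1 | methyl 4-fluoro-3-(trifluoromethylsulfonyloxy)benzoate | COC(=O)c1ccc(F)c(OS(=O)(=O)C(F)(F)F)c1
A4 | alternative 1 | methyl 3-[(1S,2S)-1-(3,5-dimethoxyphenyl)-2-(4-methoxyphenyl)-2-(4,4,5,5-tetramethyl-1,3,2-dioxaborolan-2-yl)ethyl]-4-fluorobenzoate | COc1ccc([C@@H](B2OC(C)(C)C(C)(C)O2)[C@@H](c2cc(OC)cc(OC)c2)c2cc(C(=O)OC)ccc2F)cc1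
A5 | alternative 2 | 3-bromo-2-chloro-6-(trimethylsilyl)phenyl trifluoromethanesulfonate | C[Si](C)(C)c1ccc(Br)c(Cl)c1OS(=O)(=O)C(F)(F)F
A6 | alternative 2 | 4-[(2R,3R)-3-(3,5-dimethoxyphenyl)oxiran-2-yl]phenyl trifluoromethanesulfonate | O=S(=O)(Oc1ccc([C@H]2O[C@@H]2c2cc(OC)cc(OC)c2)cc1)C(F)(F)F
A7 | alternative 2 | (2S,3S)-5-bromo-4-chloro-3-(3,5-dimethoxyphenyl)-2-[4-(trifluoromethylsulfonyloxy)phenyl]-2,3-dihydro-1-benzofuran | O=S(=O)(Oc1ccc([C@H]2Oc3ccc(Br)c(Cl)c3[C@@H]2c2cc(OC)cc(OC)c2)cc1)C(F)(F)F
A8 | alternative 2 | 1-ethenyl-3,5-dimethoxybenzene | C=Cc1cc(OC)cc(OC)c1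
A9 | alternative 3 | 4-bromo-2-[(3,5-dimethoxyphenyl)(4-methylphenylsulfonyl)methyl]phenol, racemic | Cc1ccc(S(=O)(=O)C(c2cc(OC)cc(OC)c2)c2cc(Br)ccc2O)cc1
A10 | alternative 3 | trans-1-[(4-methoxyphenyl)methyl]-2,5-dimethylthiolan-1-ium trifluoromethanesulfonate, single enantiomer (thiolane stereochemistry not shown) | COc1ccc(C[S+]2C(C)CCC2C)cc1.[O-]S(=O)(=O)C(F)(F)F
A11 | alternative 3 | (2S,3S)-5-bromo-3-(3,5-dimethoxyphenyl)-2-(4-methoxyphenyl)-2,3-dihydro-1-benzofuran | COc1ccc([C@H]2Oc3ccc(Br)cc3[C@@H]2c2cc(OC)cc(OC)c2)cc1
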